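# Proposed synthesis of chermebilaene B (38) by carbenoid insertion into the axial carbinol C–H of ring A

## The problem

Atoms are numbered in the order of the SMILES string of 38 (C1 is the ring A methyl carbon, O34 the last oxygen). Ring A (C2, C3, C5, C6, C11, C18) is a cyclohexane with two spiro centres: C11 is shared with the δ-lactone ring B (C11, C12, C13, C14, O16, C17) and C18 with ring C (C18, C19, C20, C31, O34). Ring C is fused through C20–C31 to a dioxa cage of ring D (C20, C22, C24, C33, O32, C31), ring E (C24, C25, O27, C28, C33) and ring F (C28, O30, C31, O32, C33); C31 is an ortho ester carbon and C28 an acylated ketal carbon. Of the eleven stereocentres, C6 can come from the chiral pool and control C11, and the axial C17 methylene on C11 can then steer reagents at C18, C2 and C3. C20 and C22 lie beyond O34 and must arrive as a separate enantiopure piece; C24 and C33 can be set from C22, and C28 and C31 are fixed by the cage. The C2 methyl is axial and syn-axial to C17, so it must be set under kinetic control. The cage is sensitive to aqueous acid, the tertiary C7 alcohol to dehydration, and the δ-lactone to base and to enolisation, its C13 hydrogens being more acidic than those of an open-chain ester. The key step is possible because C18 carries O34 equatorial and C19 axial, the pattern of an equatorial cyclohexanol whose axial hydrogen was replaced with retention; C19 is five atoms from that hydrogen along C19–C20–C31–O34–C18, and C20 is quaternary, so a carbenoid at C19 has no β-hydrogen.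

## Retrosynthesis

**Cage last.** The three C–O links that tie C28 and C31 into rings D, E and F (O27–C28, O30 between C28 and C31, O32–C31) are cut first, giving hydroxy acid 36 with the C28 ketone masked as a dimethyl ketal. This keeps the acid-labile cage out of every other step. The precursor has three rings fewer and only one stereocentre fewer in effect, since C28 and C31 can form in one way only. The forward step must close a caged ortho ester from a lactone and a cis-diol under dehydrating acid without harming the tertiary alcohol.

**C24–C33 by aldol.** Cutting C24–C33 leads to thioester 31 and aldehyde 33. A cut at C33–C28 or C22–C24 would not use the C25 carbonyl. An oxygen ester at C25 was rejected because base would enolise the ring B lactone first; an S-tert-butyl thioester is enolised by a boron triflate and an amine while lactones are not. The forward reaction must give the anti aldol and the correct enolate face relative to C22.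

**Adjusting C19 and C25.** Thioester 31 is traced to the key product 26 through diacid 27 and mono-thioester 28. The C19 ester is needed only to stabilise the carbenoid, and the C25 methyl ester is exchanged for the thioester. The forward steps must tell the unhindered C25 acid from the C19 acid, which sits between two quaternary carbons.

**Key cut, C18–C19.** Lactone 26 is opened at C18–C19 to diazo ester 25, the ester of the equatorial C18 alcohol with an α-quaternary acid. The neighbouring cuts are weaker: C19–C20 or C20–C31 would need a quaternary centre made next to a spiro carbon, and a polar C18–C19 bond would need a hindered enolate to attack a hindered, enolisable ketone. The insertion forms the most congested bond intramolecularly and keeps the C18 configuration. Two choices strengthen it. C25 is a methyl ester, because a tert-butyl ester could trap the carbenoid through its carbonyl oxygen with loss of isobutene. The tertiary hydroxyl is a TBS ether, because a trimethylsilyl ether would not survive the sequence.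

**Diazo group and ester bond.** The diazo group of 25 comes from α-keto ester 23 through its tosylhydrazone, because direct diazo transfer to a C19 methylene could not compete with the more acidic C13 and C24 positions. Ketone 23 comes from the C19 silyl ether 21 by way of alcohol 22, and 21 is cut at O34–C31 into alcohol 13 and acid 19. The C19 ketone is unveiled only after esterification, since with a free C31 acid it would be a β-keto acid that loses CO2. The forward esterification joins two hindered partners and is the most demanding conventional step.

**Ring A stereocentres.** Alcohol 13 comes from ketone 12 by axial hydride delivery. Ketone 12 comes from epoxy alcohol 10 by a stereospecific hydride shift from C18 to C2, which sets the axial C2 methyl under kinetic control and keeps the C3 oxygen as its TBS ether. Epoxide 10 comes from allylic alcohol 9 and that from enone 8. Conjugate addition or nucleophilic epoxidation of enone 8 would put the C3 oxygen on the wrong face, which is why the oxygen is delivered from the C18 hydroxyl.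

**Rings A and B from carvone.** Enone 8 is cut at C11–C12 and C11–C17 to silyl ether 3 of carvone hydrate 2, made from (R)-carvone 1. C17 enters first as a formyl group (4), so that acrylate 5 then adds anti to the C6 side chain (6) and the propanoate arm ends trans to it. Reduction of the aldehyde closes ring B. The precursor is a commodity terpene with the C6 configuration in place.

**Acid fragment from a cyclopentenone.** Acid 19 is reconnected between C31 and C25 to silyl enol ether 18 and ketone 17. Ketone 17 is cut at C22–C23 and C20–C19 to 2-methylcyclopent-2-en-1-one 14, a methyl Grignard reagent and methyl glyoxylate 15. The ring forces the C19 substituent trans to the new C22 methyl and leaves one enolisable position, so ozonolysis of 18 differentiates C31 (acid) from C25 (methyl ester) in one step. The conjugate addition must be enantioselective, since no other stereocentre is present.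

## Roads not taken

**Alternative 1: radical epoxy-polyene bicyclisation, then excision of the extra ring.** The cut runs through C6–C7 and C11–C18, and later through C7–C14. In the forward step Cp2TiCl (trivalent titanium), made from Cp2TiCl2 (tetravalent titanium) and manganese, opens a C14–C7 epoxide of an open chain to the C7 radical. That radical adds to C6, the C11 radical adds to C18, and the sequence ends as the exocyclic C1=C2 alkene of decalin A1.
- Merits: two rings, quaternary C11 and the C18–C19 bond arise in one step from an acyclic chain; no hindered esterification is needed.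
- Weak points: in A1, C18 is a CH carrying C19 as an acetoxymethyl group, so O34 would have to be introduced at an unactivated tertiary C–H between two substituted carbons. C3 has no oxygen. The axial C2 methyl must come from hydrogenation to the less stable epimer. The C7–C14 bond must be cleaved oxidatively afterwards. The absolute configuration rests on one enantioselective epoxidation, and such radical cascades are usually moderate in efficiency.
- Comparison: this road is better at making the C11/C18 carbon framework in one C–C bond-forming event. The chosen plan sets against it that the C18, C3 and C2 centres all derive from one alkene of 8 with defined stereochemistry, and that its C–H functionalisation takes place on an oxygen-bearing carbon.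

**Alternative 2: peracid excision of a decalin ring to unveil ring B.** The cut reconnects C7 to C14 in a bicyclic ketone. In the forward step a peracid inserts O10 between C14 and C7 (Baeyer–Villiger, the tertiary carbon migrates) and the C17 hydroxyl then takes the acyl group, giving spiro-lactone enone A2.
- Merits: ring B and the tertiary alcohol appear in one oxidation, and the migratory preference is the natural one.
- Weak points: the bicyclic precursor, with its angular hydroxymethyl group and defined C6/C11 configuration, must itself be made enantioselectively. The road solves only rings A and B and leaves the C18–C19 bond and the cage untouched.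
- Comparison: A2 is the desilyl analogue of 8, which the chosen route reaches in five steps from carvone. Alternative 2 is equal or better in avoiding the acid hydration of step 1. The chosen plan sets against it the low cost of carvone and two C–C bond formations steered by C6 alone.

**Alternative 3: inverse-demand oxa-Diels–Alder for ring D and the ortho ester carbon.** The cut removes C20–C22 and C31–O32. In the forward step a ketene acetal at C20=C31 in ring C adds, thermally or with Eu(fod)3 (trivalent europium), to a ketone-based oxadiene (O32, C33, C24, C22), giving adduct A3 with every carbon of the target.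
- Merits: convergent; C31 reaches the ortho ester level directly, with no dehydration equilibrium; C20 and C22 form together.
- Weak points: facial selectivity at C20 would have to come from ring A through the spiro carbon, and endo/exo selectivity decides C22. The tetrasubstituted ketene acetal is labile and shielded. A3 holds a C24=C33 enol ether that must be reduced with control of two centres beside a mixed ortho ester. Ring C must still be made first.
- Comparison: this road is stronger than the chosen plan exactly where the chosen plan is weakest, the late cage closure of step 24. The chosen plan sets against it that C20 and C22 are fixed early by catalyst control independent of ring A, and that C24 and C33 come from an aldol with predictable 1,2-induction.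

Key step: step 17

Remark: β is the face of ring A that carries C17 and the C6 side chain, α the opposite face. The C19 carbinol and C19 ester centres are drawn as one epimer; both serve, because C19 ends as CH2.

## Route

Step 1
Reactants: 1 (R)-carvone
Product: 2 (5R)-5-(2-hydroxypropan-2-yl)-2-methylcyclohex-2-en-1-one (carvone hydrate)
Conditions: 50% aq. H2SO4, 0 °C → rt
Reagents that add atoms: water, O
Why: Markovnikov hydration of the isolated 1,1-disubstituted alkene through the tertiary cation; the enone survives cold aqueous acid and the stereocentre (C6 of the target) is untouched.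

Step 2
Reactants: 2 carvone hydrate
Product: 3 (5R)-5-[2-(tert-butyldimethylsilyloxy)propan-2-yl]-2-methylcyclohex-2-en-1-one
Conditions: TBSOTf, 2,6-lutidine, CH2Cl2, 0 °C
Reagents that add atoms: tert-butyldimethylsilyl trifluoromethanesulfonate, CC(C)(C)[Si](C)(C)OS(=O)(=O)C(F)(F)F
Why: Silyl triflate silylation of a tertiary alcohol; the TBS ether lasts through all later steps and prevents O–H insertion in step 17.

Step 3
Reactants: 3 silyl ether
Product: 4 (5R,6Z)-5-[2-(tert-butyldimethylsilyloxy)propan-2-yl]-6-(hydroxymethylidene)-2-methylcyclohex-2-en-1-one (enol form of the C11 formyl ketone)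
Conditions: LiN(iPr)2, THF, −78 °C; CF3CH2OCHO, −78 → 0 °C
Reagents that add atoms: 2,2,2-trifluoroethyl formate, O=COCC(F)(F)F
Why: Kinetic α′-deprotonation of the cross-conjugated enone followed by Claisen formylation with the activated formate; the product rests as the chelated enol, so no stereocentre is at stake at C11 yet.

Step 4
Reactants: 4 hydroxymethylidene ketone, 5 methyl acrylate
Product: 6 methyl 3-[(1S,6R)-6-[2-(tert-butyldimethylsilyloxy)propan-2-yl]-1-formyl-3-methyl-2-oxocyclohex-3-en-1-yl]propanoate (C17 formyl cis to the C6 side chain)
Conditions: Et3N (cat.), MeCN, rt → 40 °C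
Reagents that add atoms: none
Why: Amine-catalysed Michael addition of the 1,3-dicarbonyl; the acrylate approaches C11 anti to the bulky C6 side chain, which sets the quaternary centre, and the ester enolate is protonated before it can add to C3.

Step 5
Reactants: 6 formyl keto ester
Product: 8 spiro δ-lactone enone (rings A and B; C17 cis to the C6 side chain), via hydroxy ester 7 (not isolated)
Conditions: NaBH4 (0.3 equiv), EtOH/CH2Cl2, −78 °C; then PPTS, PhH, 50 °C
Reagents that add atoms: none
Why: Chemoselective reduction, the aldehyde reacting far faster than the conjugated ketone at −78 °C, followed by acid-catalysed lactonisation of the neopentyl alcohol onto the methyl ester.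

Step 6
Reactants: 8 spiro lactone enone
Product: 9 C18 allylic alcohol (hydroxyl β and cis to C17)
Conditions: NaBH4, CeCl3·7H2O, MeOH, −78 °C
Reagents that add atoms: none
Why: Luche 1,2-reduction; hydride attacks C18 from the α face, anti to the pseudo-axial C17 methylene on the neighbouring quaternary carbon, as in the reduction of carvone to cis-carveol.

Step 7
Reactants: 9 allylic alcohol
Product: 10 C2–C3 β-epoxy alcohol (epoxide cis to the C18 hydroxyl)
Conditions: VO(acac)2 (tetravalent vanadium, cat.), t-BuOOH, CH2Cl2, 0 °C → rt
Reagents that add atoms: tert-butyl hydroperoxide, CC(C)(C)OO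
Why: Hydroxyl-directed epoxidation through the vanadium alkoxide delivers oxygen to the face of C2=C3 syn to the C18 hydroxyl, which fixes the C3–O configuration; no other alkene is present.

Step 8
Reactants: 10 epoxy alcohol
Product: 12 ring A ketone (C18 ketone; C3 OTBS β; C2 methyl β and axial), via C18 silyl ether 11 (not isolated)
Conditions: TBSOTf (2.2 equiv), iPr2NEt, 4 Å MS, CH2Cl2, −78 → −40 °C
Reagents that add atoms: tert-butyldimethylsilyl trifluoromethanesulfonate, CC(C)(C)[Si](C)(C)OS(=O)(=O)C(F)(F)F
Why: Semipinacol hydride shift of an epoxy silyl ether (non-aldol aldol rearrangement): the silyl triflate opens the epoxide at tertiary C2 while the anti-periplanar C18–H migrates to C2 with inversion. C2 therefore gains hydrogen on the α face (methyl β), C3 keeps its oxygen as the TBS ether and C18 becomes the ketone.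

Step 9
Reactants: 12 ring A ketone
Product: 13 ring A alcohol (equatorial β C18 hydroxyl; axial α C18–H)
Conditions: NaBH4, CeCl3·7H2O, MeOH/THF, −78 → −40 °C
Reagents that add atoms: none
Why: Hydride adds axially from the α face because the β face is flanked by the axial C1 methyl and the axial C17 methylene on both α-carbons; cold, cerium-buffered conditions limit C2 epimerisation and β-elimination of the silyloxy group.

Step 10
Reactants: 14 2-methylcyclopent-2-en-1-one, 15 methyl glyoxylate
Product: 17 methyl 2-hydroxy-2-[(1S,2S)-1,2-dimethyl-5-oxocyclopentyl]acetate, via bromomagnesium enolate 16 (not isolated)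
Conditions: MeMgBr (1.05 equiv), Cu(OTf)2 (divalent copper, 3 mol%), chiral imidazolinium carbene precursor (4 mol%, enantiomer giving 3S), Et2O, −30 °C; then 15, −78 °C; aq. NH4Cl
Reagents that add atoms: methylmagnesium bromide, C[Mg]Br
Why: Copper-catalysed asymmetric conjugate addition sets C22, and the magnesium enolate is trapped by aldol addition to the glyoxylate anti to the new methyl. This sets quaternary C20 with the two methyl groups cis on the ring; the C19 carbinol configuration is of no consequence.

Step 11
Reactants: 17 hydroxy keto ester
Product: 18 bis(triethylsilyl) derivative (C31–C25 silyl enol ether and C19 silyl ether)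
Conditions: Et3SiOTf (2.3 equiv), Et3N, CH2Cl2, 0 °C
Reagents that add atoms: triethylsilyl trifluoromethanesulfonate, CC[Si](CC)(CC)OS(=O)(=O)C(F)(F)F
Why: Soft enolisation; the ketone has α-hydrogens only at C25, so a single silyl enol ether forms, and the C19 hydroxyl is silylated in the same operation.

Step 12
Reactants: 18 bis-silyl compound
Product: 19 (2S,3S)-5-methoxy-2-[2-methoxy-2-oxo-1-(triethylsilyloxy)ethyl]-2,3-dimethyl-5-oxopentanoic acid (C31 acid)
Conditions: O3, CH2Cl2/MeOH, NaHCO3, −78 °C; then Ac2O, Et3N, 0 °C → rt; aqueous work-up
Reagents that add atoms: ozone, [O-][O+]=O; methanol, CO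
Why: Ozonolysis of the silyl enol ether gives the silyl ester at C31 and a carbonyl oxide at C25, which methanol traps as the methoxy hydroperoxide. Acetylation and base-induced fragmentation turn this into the methyl ester, and aqueous work-up frees the C31 acid, so the two termini are differentiated in one step.

Step 13
Reactants: 19 acid, 13 ring A alcohol
Product: 21 C18 ester of alcohol 13 and acid 19 (C19 OTES; C25 methyl ester), via acid chloride 20 (not isolated)
Conditions: Me2C=C(Cl)NMe2, CH2Cl2, 0 °C → rt; then 13, DMAP, Et3N, ClCH2CH2Cl, 60 °C
Reagents that add atoms: none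
Why: DMAP-catalysed acylation of a hindered secondary alcohol by an α-quaternary acid chloride; the chloroenamine forms the acid chloride without free acid, which spares the silyl ethers, and no stereocentre is touched.

Step 14
Reactants: 21 silyl ether ester
Product: 22 C19 hydroxy ester
Conditions: HF·pyridine, pyridine, THF, 0 °C
Reagents that add atoms: none
Why: Buffered fluoride removes the triethylsilyl ether selectively, since TES ethers are cleaved much faster than secondary or tertiary TBS ethers.

Step 15
Reactants: 22 hydroxy ester
Product: 23 C19 α-keto ester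
Conditions: Dess–Martin periodinane, NaHCO3, CH2Cl2, rt
Reagents that add atoms: none
Why: Dess–Martin oxidation of the α-hydroxy ester under buffered conditions; the ketone is made only after esterification because with a free C31 acid it would be a β-keto acid prone to decarboxylation.

Step 16
Reactants: 23 α-keto ester
Product: 25 C19 diazo ester (key precursor), via tosylhydrazone 24 (not isolated)
Conditions: TsNHNH2, THF, 40 °C; then DBU, CH2Cl2, 0 °C → rt
Reagents that add atoms: p-toluenesulfonyl hydrazide, Cc1ccc(cc1)S(=O)(=O)NN
Why: The activated ketone condenses with tosylhydrazide, and DBU eliminates sulfinate from the hydrazone anion (first stage of the Bamford–Stevens reaction), the usual way to α-diazo esters that carry a tertiary alkyl group on the diazo carbon.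

Step 17
Reactants: 25 diazo ester
Product: 26 spiro γ-lactone with rings A, B and C (C19 methyl ester drawn as one epimer; C25 methyl ester)
Conditions: Rh2(O2CCPh3)4 (divalent rhodium, 2 mol%), CH2Cl2, slow addition, 25 → 40 °C
Reagents that add atoms: none
Why: Loss of N2 on the dirhodium tetracarboxylate gives an electrophilic carbenoid at C19, which reaches the axial C18–H through a five-membered transition state (C19, C20, C31, O34, C18) and inserts in one concerted three-centre step. The closest known reaction type is the intramolecular 1,5 C–H insertion of α-diazo ester carbenoids into C–H bonds on oxygen-bearing carbon, including the carbinol C–H of esters, which proceeds with retention. Ring C closes as a five-membered lactone by C18–C19 bond formation. C18 keeps the configuration set in step 9, so O34 stays equatorial and C19 becomes axial; C19 forms as ester epimers, which does not matter because it becomes CH2 in step 20. The step needs site selectivity, and the substrate supplies it: quaternary C20 excludes a 1,2-hydride shift, C18–H is the only oxygen-activated C–H five atoms from the carbenoid, the other candidates (C2–H, C24–H2, C23–H3) would close six- or four-membered rings, and the axial C18–H lies on the α face away from the axial C1 methyl and C17 methylene. Chemoselectivity rests on the silylated hydroxyls, on the C25 methyl ester, whose carbonyl can add to the carbenoid only reversibly, and on the bulky triphenylacetate ligands, which disfavour dimerisation and 1,2-migration. The ester oxygen activates less than an ether oxygen and the ester must reach its s-cis conformer, so the substrate is added slowly at high dilution, and the gem-disubstitution at C20 favours the folded conformer.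

Step 18
Reactants: 26 diester lactone
Product: 27 C19,C25 diacid
Conditions: LiI, EtOAc, reflux; aq. HCl
Reagents that add atoms: none
Why: SN2 dealkylation of both methyl esters by iodide at the methyl carbon; the lactone O-alkyl carbons are neopentyl (C17) and tertiary (C18) and are not attacked, and the non-basic medium avoids β-elimination of O34 from the C19 ester.

Step 19
Reactants: 27 diacid
Product: 28 C25 S-tert-butyl thioester C19 acid
Conditions: t-BuSH, EDC·HCl (1.05 equiv), DMAP (cat.), CH2Cl2, −20 → 0 °C
Reagents that add atoms: 2-methylpropane-2-thiol, CC(C)(C)S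
Why: Carbodiimide thioesterification (Steglich type) with limiting carbodiimide; the C25 acid is a primary-alkyl acid, while the C19 acid lies between two quaternary carbons and reacts much more slowly.

Step 20
Reactants: 28 thioester acid
Product: 31 C19 methylene tricycle with the C25 S-tert-butyl thioester, via acid chloride 29 (not isolated), via thiohydroxamate ester 30 (not isolated)
Conditions: Me2C=C(Cl)NMe2, CH2Cl2, 0 °C → rt; then sodium 2-thioxopyridin-1(2H)-olate, DMAP (cat.), t-BuSH, PhH, hν, 80 °C
Reagents that add atoms: none
Why: Barton reductive decarboxylation; the thiohydroxamate ester fragments under light to the C19 radical, which the thiol reduces faster than any β-scission of the C18–O34 bond, and the thioester is inert to the radical chain.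

Step 21
Reactants: 32 methyl 2,2-dimethoxypropanoate
Product: 33 2,2-dimethoxypropanal
Conditions: iBu2AlH, CH2Cl2, −78 °C; Rochelle salt
Reagents that add atoms: none
Why: Half-reduction of an α,α-dialkoxy ester; the chelated aluminium hemiacetal is stable at −78 °C and releases the aldehyde only on work-up.

Step 22
Reactants: 31 thioester, 33 2,2-dimethoxypropanal
Product: 35 anti-aldol adduct (C24–C33 bond; C33 hydroxyl; C28 dimethyl ketal), via boron enolate 34 (not isolated)
Conditions: Bu2BOTf, iPr2NEt, CH2Cl2, −78 → 0 °C; then 33, −78 → −20 °C; pH 7 buffer/MeOH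
Reagents that add atoms: none
Why: The boron triflate and amine enolise the S-tert-butyl thioester but not the lactones and give the enolate with C22 trans to the boron-bearing oxygen, so the Zimmerman–Traxler chair delivers the anti aldol. The aldehyde approaches the enolate face anti to quaternary C20 with the C22–H in the enolate plane (A1,3 strain), which sets C24 relative to C22.

Step 23
Reactants: 35 aldol thioester
Product: 36 C25 carboxylic acid
Conditions: AgNO3, 2,6-lutidine, THF/H2O, rt
Reagents that add atoms: water, O
Why: Thiophilic silver activation hydrolyses the thioester under nearly neutral conditions that leave the ketal, the silyl ethers and both lactones untouched.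

Step 24
Reactants: 36 hydroxy acid
Product: 38 chermebilaene B, via seco keto acid 37 (not isolated)
Conditions: 48% aq. HF, MeCN, 0 °C → rt; evaporation; then TsOH·H2O (cat.), 4 Å MS, CH2Cl2, rt
Reagents that add atoms: none
Why: HF removes both TBS groups and the acidic medium hydrolyses the ketal. The γ-keto acid closes to the hydroxy lactone (ring E), and its cis C28 and C33 hydroxyls condense with the C31 lactone carbonyl under dehydrating acid (acid-catalysed ortho ester formation from a lactone and a cis-diol, as in caged ortho esters), closing rings F and D. C28 and C31 can form only with the configurations dictated by C20, C22, C24 and C33.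

## Compound list

1 | (R)-carvone | CC(=C)[C@@H]1CC=C(C)C(=O)C1 | starting material
2 | (5R)-5-(2-hydroxypropan-2-yl)-2-methylcyclohex-2-en-1-one | CC1=CC[C@@H](C(C)(C)O)CC1=O | intermediate
3 | (5R)-5-[2-(tert-butyldimethylsilyloxy)propan-2-yl]-2-methylcyclohex-2-en-1-one | CC1=CC[C@@H](C(C)(C)O[Si](C)(C)C(C)(C)C)CC1=O | intermediate
4 | (5R,6Z)-5-[2-(tert-butyldimethylsilyloxy)propan-2-yl]-6-(hydroxymethylidene)-2-methylcyclohex-2-en-1-one | CC1=CC[C@@H](C(C)(C)O[Si](C)(C)C(C)(C)C)/C(=C/O)C1=O | intermediate
5 | methyl acrylate | C=CC(=O)OC | starting material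
6 | methyl 3-[(1S,6R)-6-[2-(tert-butyldimethylsilyloxy)propan-2-yl]-1-formyl-3-methyl-2-oxocyclohex-3-en-1-yl]propanoate | CC1=CC[C@@H](C(C)(C)O[Si](C)(C)C(C)(C)C)[C@](C=O)(CCC(=O)OC)C1=O | intermediate
7 | C17 hydroxymethyl keto ester | CC1=CC[C@@H](C(C)(C)O[Si](C)(C)C(C)(C)C)[C@](CO)(CCC(=O)OC)C1=O | intermediate (not isolated)
8 | spiro δ-lactone enone, rings A and B | CC1=CC[C@@H](C(C)(C)O[Si](C)(C)C(C)(C)C)[C@]2(CCC(=O)OC2)C1=O | intermediate
9 | C18 allylic alcohol, hydroxyl cis to C17 | CC1=CC[C@@H](C(C)(C)O[Si](C)(C)C(C)(C)C)[C@]2(CCC(=O)OC2)[C@H]1O | intermediate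
10 | C2–C3 epoxy alcohol, epoxide cis to the C18 hydroxyl | C[C@]12O[C@H]1C[C@@H](C(C)(C)O[Si](C)(C)C(C)(C)C)[C@]3(CCC(=O)OC3)[C@H]2O | intermediate
11 | C18 O-TBS ether of the epoxy alcohol | C[C@]12O[C@H]1C[C@@H](C(C)(C)O[Si](C)(C)C(C)(C)C)[C@]3(CCC(=O)OC3)[C@H]2O[Si](C)(C)C(C)(C)C | intermediate (not isolated)
12 | ring A ketone, C3 OTBS and C2 methyl cis | C[C@H]1[C@@H](O[Si](C)(C)C(C)(C)C)C[C@@H](C(C)(C)O[Si](C)(C)C(C)(C)C)[C@]2(CCC(=O)OC2)C1=O | intermediate
13 | ring A alcohol, equatorial C18 hydroxyl | C[C@H]1[C@@H](O[Si](C)(C)C(C)(C)C)C[C@@H](C(C)(C)O[Si](C)(C)C(C)(C)C)[C@]2(CCC(=O)OC2)[C@H]1O | intermediate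
14 | 2-methylcyclopent-2-en-1-one | CC1=CCCC1=O | starting material
15 | methyl glyoxylate | O=CC(=O)OC | starting material
16 | bromomagnesium (3S)-2,3-dimethylcyclopent-1-en-1-olate | C[C@H]1CCC(O[Mg]Br)=C1C | intermediate (not isolated)
17 | methyl 2-hydroxy-2-[(1S,2S)-1,2-dimethyl-5-oxocyclopentyl]acetate | C[C@H]1CCC(=O)[C@]1(C)[C@H](O)C(=O)OC | intermediate
18 | bis(triethylsilyl) enol ether and C19 silyl ether | C[C@H]1CC=C(O[Si](CC)(CC)CC)[C@]1(C)[C@H](O[Si](CC)(CC)CC)C(=O)OC | intermediate
19 | (2S,3S)-5-methoxy-2-[2-methoxy-2-oxo-1-(triethylsilyloxy)ethyl]-2,3-dimethyl-5-oxopentanoic acid | OC(=O)[C@](C)([C@H](O[Si](CC)(CC)CC)C(=O)OC)[C@@H](C)CC(=O)OC | intermediate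
20 | acid chloride of acid 19 | ClC(=O)[C@](C)([C@H](O[Si](CC)(CC)CC)C(=O)OC)[C@@H](C)CC(=O)OC | intermediate (not isolated)
21 | C18 ester with C19 OTES | C[C@H]1[C@@H](O[Si](C)(C)C(C)(C)C)C[C@@H](C(C)(C)O[Si](C)(C)C(C)(C)C)[C@]2(CCC(=O)OC2)[C@H]1OC(=O)[C@](C)([C@H](O[Si](CC)(CC)CC)C(=O)OC)[C@@H](C)CC(=O)OC | intermediate
22 | C19 hydroxy ester | C[C@H]1[C@@H](O[Si](C)(C)C(C)(C)C)C[C@@H](C(C)(C)O[Si](C)(C)C(C)(C)C)[C@]2(CCC(=O)OC2)[C@H]1OC(=O)[C@](C)([C@H](O)C(=O)OC)[C@@H](C)CC(=O)OC | intermediate
23 | C19 α-keto ester | C[C@H]1[C@@H](O[Si](C)(C)C(C)(C)C)C[C@@H](C(C)(C)O[Si](C)(C)C(C)(C)C)[C@]2(CCC(=O)OC2)[C@H]1OC(=O)[C@](C)(C(=O)C(=O)OC)[C@@H](C)CC(=O)OC | intermediate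
24 | C19 tosylhydrazone | C[C@H]1[C@@H](O[Si](C)(C)C(C)(C)C)C[C@@H](C(C)(C)O[Si](C)(C)C(C)(C)C)[C@]2(CCC(=O)OC2)[C@H]1OC(=O)[C@](C)(C(=NNS(=O)(=O)c3ccc(C)cc3)C(=O)OC)[C@@H](C)CC(=O)OC | intermediate (not isolated)
25 | C19 diazo ester, key precursor | C[C@H]1[C@@H](O[Si](C)(C)C(C)(C)C)C[C@@H](C(C)(C)O[Si](C)(C)C(C)(C)C)[C@]2(CCC(=O)OC2)[C@H]1OC(=O)[C@](C)(C(=[N+]=[N-])C(=O)OC)[C@@H](C)CC(=O)OC | intermediate
26 | spiro γ-lactone with rings A, B and C, key product | C[C@H]1[C@@H](O[Si](C)(C)C(C)(C)C)C[C@@H](C(C)(C)O[Si](C)(C)C(C)(C)C)[C@]2(CCC(=O)OC2)[C@]12[C@H](C(=O)OC)[C@@](C)(C(=O)O2)[C@@H](C)CC(=O)OC | intermediate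
27 | C19,C25 diacid | C[C@H]1[C@@H](O[Si](C)(C)C(C)(C)C)C[C@@H](C(C)(C)O[Si](C)(C)C(C)(C)C)[C@]2(CCC(=O)OC2)[C@]12[C@H](C(=O)O)[C@@](C)(C(=O)O2)[C@@H](C)CC(=O)O | intermediate
28 | C25 S-tert-butyl thioester C19 acid | C[C@H]1[C@@H](O[Si](C)(C)C(C)(C)C)C[C@@H](C(C)(C)O[Si](C)(C)C(C)(C)C)[C@]2(CCC(=O)OC2)[C@]12[C@H](C(=O)O)[C@@](C)(C(=O)O2)[C@@H](C)CC(=O)SC(C)(C)C | intermediate
29 | C19 acid chloride | C[C@H]1[C@@H](O[Si](C)(C)C(C)(C)C)C[C@@H](C(C)(C)O[Si](C)(C)C(C)(C)C)[C@]2(CCC(=O)OC2)[C@]12[C@H](C(Cl)=O)[C@@](C)(C(=O)O2)[C@@H](C)CC(=O)SC(C)(C)C | intermediate (not isolated)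
30 | C19 thiohydroxamate (Barton) ester | C[C@H]1[C@@H](O[Si](C)(C)C(C)(C)C)C[C@@H](C(C)(C)O[Si](C)(C)C(C)(C)C)[C@]2(CCC(=O)OC2)[C@]12[C@H](C(=O)On3ccccc3=S)[C@@](C)(C(=O)O2)[C@@H](C)CC(=O)SC(C)(C)C | intermediate (not isolated)
31 | C19 methylene tricycle, C25 S-tert-butyl thioester | C[C@H]1[C@@H](O[Si](C)(C)C(C)(C)C)C[C@@H](C(C)(C)O[Si](C)(C)C(C)(C)C)[C@]2(CCC(=O)OC2)[C@]12C[C@@](C)(C(=O)O2)[C@@H](C)CC(=O)SC(C)(C)C | intermediate
32 | methyl 2,2-dimethoxypropanoate | COC(=O)C(C)(OC)OC | starting material
33 | 2,2-dimethoxypropanal | CC(OC)(OC)C=O | intermediate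
34 | dibutylboron enolate of 31, C22 trans to the boron-bearing oxygen | C[C@H]1[C@@H](O[Si](C)(C)C(C)(C)C)C[C@@H](C(C)(C)O[Si](C)(C)C(C)(C)C)[C@]2(CCC(=O)OC2)[C@]12C[C@@](C)(C(=O)O2)[C@@H](C)/C=C(/OB(CCCC)CCCC)SC(C)(C)C | intermediate (not isolated)
35 | anti-aldol thioester | C[C@H]1[C@@H](O[Si](C)(C)C(C)(C)C)C[C@@H](C(C)(C)O[Si](C)(C)C(C)(C)C)[C@]2(CCC(=O)OC2)[C@]12C[C@@](C)(C(=O)O2)[C@@H](C)[C@H]([C@H](O)C(C)(OC)OC)C(=O)SC(C)(C)C | intermediate
36 | C25 carboxylic acid with C33 hydroxyl and C28 ketal | C[C@H]1[C@@H](O[Si](C)(C)C(C)(C)C)C[C@@H](C(C)(C)O[Si](C)(C)C(C)(C)C)[C@]2(CCC(=O)OC2)[C@]12C[C@@](C)(C(=O)O2)[C@@H](C)[C@H]([C@H](O)C(C)(OC)OC)C(=O)O | intermediate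
37 | seco keto acid triol | C[C@H]1[C@@H](O)C[C@@H](C(C)(C)O)[C@]2(CCC(=O)OC2)[C@]12C[C@@](C)(C(=O)O2)[C@@H](C)[C@H]([C@H](O)C(C)=O)C(=O)O | intermediate (not isolated)
38 | chermebilaene B | C[C@H]1[C@@H](O)C[C@@H](C(C)(C)O)[C@]2(CCC(=O)OC2)[C@]12C[C@]1(C)[C@@H](C)[C@H]3C(=O)O[C@@]4(C)O[C@@]1(O[C@@H]34)O2 | target

## Step count and least certain steps

Total step count: 24. Longest linear sequence: 20 steps (steps 1–9, 13–20, 22–24, from (R)-carvone).

**Step 17 (key step).** The carbenoid may be used up by other paths before it reaches the hindered carbinol C–H, which is only weakly activated by an ester oxygen and accessible only from the s-cis ester conformer. These paths are reversible ylide formation at the C25 ester followed by dimerisation, 1,2-migration of a C20 substituent, and insertion into adventitious water. The fallback forms C18–C19 as a polar bond. It sets out from 14 and ketone 12. The conjugate addition of step 10, with enolate 16 trapped by methyl bromoacetate, gives methyl 2-[(1R,2S)-1,2-dimethyl-5-oxocyclopentyl]acetate F1. Et3SiOTf/Et3N converts the ring ketone into the silyl enol ether F2, which leaves the ester methylene as the only acidic site. Its lithium enolate (LiN(iPr)2, then CeCl3) adds to ketone 12 from the open axial α face to give the tertiary alcohol F3. Ozonolysis with the work-up of step 12 frees the C31 acid, which lactonises onto the C18 hydroxyl, and the route is rejoined at 26.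

**Step 13.** Acylation of the hindered alcohol by the α-quaternary acid chloride may be so slow that the acid chloride decomposes (loss of silyl chloride to a β-lactone) or that 13 translactonises. The fallback esterifies earlier, at a less hindered alcohol. It sets out from allylic alcohol 9 and acid chloride 20, which give the allylic ester F4. Hydroboration from the α face (BH3·SMe2; NaBO3) installs the C2 hydrogen correctly and gives the axial C3 alcohol F5. Dess–Martin oxidation gives the C3 ketone F6, and NaBH4/CeCl3 gives the equatorial C3 alcohol F7. Silylation with TBSOTf rejoins the route at 21.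

**Step 24.** Cage closure may stop short because the dehydration equilibrium is not driven to the ortho ester, or the tertiary alcohol may dehydrate under acid. The fallback replaces the acid-driven dehydration by an irreversible silyl-transfer condensation. It sets out from 36. Aqueous acetic acid hydrolyses the ketal with the TBS ethers kept and gives the ring E hydroxy lactone diol F8. TMSCl/imidazole gives its bis(trimethylsilyl) ether F9. Catalytic TMSOTf at −78 °C condenses the two silyl ethers with the C31 lactone carbonyl, with loss of hexamethyldisiloxane, to give the bis-TBS cage F10. HF·pyridine then gives 38.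

**Step 22.** Enolisation of the β-branched thioester may be incomplete, or the facial preference set by C22 may be too weak, which would give C24/C33 diastereomers. The fallback changes the nucleophile to an enamine under catalyst control. It sets out from thioester 31. Et3SiH with Pd/C (Fukuyama reduction) gives the C25 aldehyde F11. A D-proline-catalysed cross-aldol with the non-enolisable aldehyde 33 gives the anti-aldol aldehyde F12. NaClO2 oxidation rejoins the route at 36.

**Step 10.** Methyl transfer to a five-membered α-substituted enone may proceed with low enantioselectivity, or the hindered enolate may give retro-aldol on trapping. The fallback sets C22 by asymmetric hydride addition instead. It sets out from commercial 2,3-dimethylcyclopent-2-en-1-one F13 and 15. Conjugate reduction with CuCl (monovalent copper), NaOtBu, p-Tol-BINAP and Ph2SiH2 gives the (3S) silyl enol ether F14. A Mukaiyama aldol with 15 (BF3·OEt2, −78 °C) rejoins the route at 17.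

**Step 8.** The cationic rearrangement may take another course (migration of C11 with ring contraction instead of hydride), or the β-silyloxy ketone may epimerise at C2. The fallback opens the epoxide reductively. It sets out from 10. Cp2TiCl (trivalent titanium, from Cp2TiCl2 and Mn) with 1,4-cyclohexadiene gives the C3,C18 diol F15, the C2 hydrogen being delivered from the α face. Selective silylation of the less hindered C3 hydroxyl (TBSCl, imidazole) rejoins the route at 13, without passing through 12.

## Further compounds

F1 | step 17 | methyl 2-[(1R,2S)-1,2-dimethyl-5-oxocyclopentyl]acetate | C[C@H]1CCC(=O)[C@]1(C)CC(=O)OC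
F2 | step 17 | triethylsilyl enol ether of F1 | C[C@H]1CC=C(O[Si](CC)(CC)CC)[C@]1(C)CC(=O)OC
F3 | step 17 | C18 tertiary alcohol from aldol addition of F2 to ketone 12 | C[C@H]1[C@@H](O[Si](C)(C)C(C)(C)C)C[C@@H](C(C)(C)O[Si](C)(C)C(C)(C)C)[C@]2(CCC(=O)OC2)[C@]1(O)[C@H](C(=O)OC)[C@]3(C)[C@@H](C)CC=C3O[Si](CC)(CC)CC
F4 | step 13 | C18 ester of allylic alcohol 9 with acid 19 | CC1=CC[C@@H](C(C)(C)O[Si](C)(C)C(C)(C)C)[C@]2(CCC(=O)OC2)[C@H]1OC(=O)[C@](C)([C@H](O[Si](CC)(CC)CC)C(=O)OC)[C@@H](C)CC(=O)OC
F5 | step 13 | axial C3 alcohol from hydroboration | C[C@H]1[C@H](O)C[C@@H](C(C)(C)O[Si](C)(C)C(C)(C)C)[C@]2(CCC(=O)OC2)[C@H]1OC(=O)[C@](C)([C@H](O[Si](CC)(CC)CC)C(=O)OC)[C@@H](C)CC(=O)OC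
F6 | step 13 | C3 ketone | C[C@H]1C(=O)C[C@@H](C(C)(C)O[Si](C)(C)C(C)(C)C)[C@]2(CCC(=O)OC2)[C@H]1OC(=O)[C@](C)([C@H](O[Si](CC)(CC)CC)C(=O)OC)[C@@H](C)CC(=O)OC
F7 | step 13 | equatorial C3 alcohol | C[C@H]1[C@@H](O)C[C@@H](C(C)(C)O[Si](C)(C)C(C)(C)C)[C@]2(CCC(=O)OC2)[C@H]1OC(=O)[C@](C)([C@H](O[Si](CC)(CC)CC)C(=O)OC)[C@@H](C)CC(=O)OC
F8 | step 24 | ring E hydroxy lactone diol with both TBS ethers (C28 hemiketal epimers) | C[C@H]1[C@@H](O[Si](C)(C)C(C)(C)C)C[C@@H](C(C)(C)O[Si](C)(C)C(C)(C)C)[C@]2(CCC(=O)OC2)[C@]12C[C@@](C)(C(=O)O2)[C@@H](C)[C@H]3C(=O)OC(C)(O)[C@H]3O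
F9 | step 24 | bis(trimethylsilyl) ether of F8 | C[C@H]1[C@@H](O[Si](C)(C)C(C)(C)C)C[C@@H](C(C)(C)O[Si](C)(C)C(C)(C)C)[C@]2(CCC(=O)OC2)[C@]12C[C@@](C)(C(=O)O2)[C@@H](C)[C@H]3C(=O)OC(C)(O[Si](C)(C)C)[C@H]3O[Si](C)(C)C
F10 | step 24 | bis-TBS ether of chermebilaene B | C[C@H]1[C@@H](O[Si](C)(C)C(C)(C)C)C[C@@H](C(C)(C)O[Si](C)(C)C(C)(C)C)[C@]2(CCC(=O)OC2)[C@]12C[C@]1(C)[C@@H](C)[C@H]3C(=O)O[C@@]4(C)O[C@@]1(O[C@@H]34)O2
F11 | step 22 | C25 aldehyde | C[C@H]1[C@@H](O[Si](C)(C)C(C)(C)C)C[C@@H](C(C)(C)O[Si](C)(C)C(C)(C)C)[C@]2(CCC(=O)OC2)[C@]12C[C@@](C)(C(=O)O2)[C@@H](C)CC=O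
F12 | step 22 | anti-aldol aldehyde | C[C@H]1[C@@H](O[Si](C)(C)C(C)(C)C)C[C@@H](C(C)(C)O[Si](C)(C)C(C)(C)C)[C@]2(CCC(=O)OC2)[C@]12C[C@@](C)(C(=O)O2)[C@@H](C)[C@H]([C@H](O)C(C)(OC)OC)C=O
F13 | step 10 | 2,3-dimethylcyclopent-2-en-1-one | CC1=C(C)C(=O)CC1
F14 | step 10 | (3S)-2,3-dimethylcyclopent-1-en-1-yl diphenylsilyl ether | C[C@H]1CCC(O[SiH](c2ccccc2)c2ccccc2)=C1C
F15 | step 8 | C3,C18 diol | C[C@H]1[C@@H](O)C[C@@H](C(C)(C)O[Si](C)(C)C(C)(C)C)[C@]2(CCC(=O)OC2)[C@H]1O
A1 | alternative 1 | hydroxy decalin with exocyclic C1=C2 alkene and C19 acetate | C=C1CC[C@H]2C(C)(C)[C@@H](O)CC[C@]2(CO[Si](C)(C)C(C)(C)C)[C@H]1COC(C)=O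
A2 | alternative 2 | ring A/B spiro-lactone enone with the tertiary alcohol | CC1=CC[C@@H](C(C)(C)O)[C@]2(CCC(=O)OC2)C1=O
A3 | alternative 3 | ring D ortho ester adduct | C[C@H]1[C@@H](O[Si](C)(C)C(C)(C)C)C[C@@H](C(C)(C)O)[C@]2(CCC(=O)OC2)[C@]12C[C@]1(C)[C@@H](C)C(C(=O)OC)=C(C3(C)OCCO3)O[C@]1(OC)O2
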